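## Retrosynthetic overview

1. Target 11 ⇐ dimethyl ester 10 by saponification of both esters.
2. 10 ⇐ aryl triflate/aryl chloride 6 + 2 × heptanal 7. Both aryl–C1 bonds of the heptyl chains are made in one operation. Heptanal C1, normally an electrophile, acts as a carbanion through its N–H hydrazone and joins two electrophilic aryl carbons; loss of N2 leaves the CH2 directly.
3. 6 ⇐ 5 by monotriflation; 5 ⇐ SNAr of the 4-OH of methyl 2,4,6-trihydroxybenzoate 4 on fluoro ester 3.
4. 3 ⇐ 3-chloro-5-fluoroanisole 1 by lithiation between the halogens and methoxycarbonylation.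
5. Both benzene rings are bought; no ring is formed.

Assumption: the target has no stereocentre and is achiral, so the "single enantiomer" is the compound itself and no stereocontrol is needed.

## Route

Step 1
Reactants: 1 3-chloro-5-fluoroanisole
Product: 3 methyl 2-chloro-6-fluoro-4-methoxybenzoate, via aryllithium 2 (not isolated)
Conditions: LDA (1.1 equiv), THF, −78 °C, 1 h; then cannulated into ClCO2Me (2 equiv), THF, −78 °C → rt
Reagents that add atoms: methyl chloroformate, COC(=O)Cl
Why: Directed ortho-metalation, where the C–H flanked by F and Cl (para to OMe) is the most acidic toward a lithium amide, the aryllithium is stable at −78 °C, and inverse quench with the chloroformate gives the ester without over-addition.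

Step 2
Reactants: 3 methyl 2-chloro-6-fluoro-4-methoxybenzoate; 4 methyl 2,4,6-trihydroxybenzoate (1.3 equiv)
Product: 5 methyl 2-chloro-6-[3,5-dihydroxy-4-(methoxycarbonyl)phenoxy]-4-methoxybenzoate
Conditions: Cs2CO3 (1.3 equiv), DMSO, 90 °C
Reagents that add atoms: none
Why: SNAr (addition–elimination), where the 4-OH of 4 is the most acidic and the only unhindered phenol not held by the ester, and its phenoxide displaces fluoride ortho to the ester of 3 (F far better than Cl as SNAr leaving group), so a single diaryl ether forms.

Step 3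
Reactants: 5 methyl 2-chloro-6-[3,5-dihydroxy-4-(methoxycarbonyl)phenoxy]-4-methoxybenzoate
Product: 6 methyl 2-chloro-6-[3-hydroxy-4-(methoxycarbonyl)-5-(trifluoromethanesulfonyloxy)phenoxy]-4-methoxybenzoate
Conditions: Tf2O (1.05 equiv), pyridine (3 equiv), CH2Cl2, −40 → 0 °C
Reagents that add atoms: trifluoromethanesulfonic anhydride, O=S(=O)(OS(=O)(=O)C(F)(F)F)C(F)(F)F
Why: Phenol O-sulfonylation, where the two OH groups are equivalent but only one can chelate the ester C=O at a time, and after the first triflation the remaining OH is locked in that hydrogen bond on a more electron-poor ring, so one equivalent of Tf2O stops at the monotriflate.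

Step 4
Reactants: 6 methyl 2-chloro-6-[3-hydroxy-4-(methoxycarbonyl)-5-(trifluoromethanesulfonyloxy)phenoxy]-4-methoxybenzoate; 7 heptanal (3.0 equiv); 8 hydrazine, used as the monohydrate (3.3 equiv)
Product: 10 methyl 2-heptyl-6-[3-heptyl-5-hydroxy-4-(methoxycarbonyl)phenoxy]-4-methoxybenzoate, via heptanal hydrazone 9 (not isolated)
Conditions: 7, N2H4·H2O, THF, rt, 30 min, 4 Å MS; then 6, Ni(cod)2 (20 mol %), PMe3 (40 mol %), DBU (4 equiv), THF, 60 °C
Reagents that add atoms: none
Why: Proposed new method: oxidative addition of Ar–OTf and Ar–Cl (both ortho to an ester) to Ni(0)/PMe3 is followed by N-deprotonation of hydrazone 9 on nickel, the aza-enamine-type nickel hydrazonide forms the aryl–carbon bond at the former carbonyl carbon through a six-membered transition state, and the resulting N–H diazene loses N2 under DBU (Wolff–Kishner-type) to leave Ar–CH2–C6H13; the closest known reaction type is the nickel-catalysed deoxygenative cross-coupling of aldehyde N–H hydrazones with aryl halides and aryl sulfonates, which tolerates esters, and what is new is the twofold coupling, the aliphatic hydrazone and the ortho-ester electrophiles; no stereocentre is formed.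

Step 5
Reactants: 10 methyl 2-heptyl-6-[3-heptyl-5-hydroxy-4-(methoxycarbonyl)phenoxy]-4-methoxybenzoate
Product: 11 4-(2-carboxy-3-heptyl-5-methoxyphenoxy)-2-heptyl-6-hydroxybenzoic acid (target)
Conditions: KOH (10 equiv), DMSO/H2O 4:1, 90 °C; then 1 M HCl, 0 °C, to pH 2
Reagents that add atoms: potassium hydroxide, [K+].[OH-]
Why: Saponification (BAc2) of both shielded methyl esters by hydroxide in wet DMSO, where the salicylate half stays as its phenoxide–carboxylate (the base-stable Kolbe–Schmitt-type salt) and is protonated only in the cold, so it does not decarboxylate.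

## Compound list

1 | 3-chloro-5-fluoroanisole (1-chloro-3-fluoro-5-methoxybenzene) | COc1cc(F)cc(Cl)c1 | starting material
2 | (2-chloro-6-fluoro-4-methoxyphenyl)lithium | [Li]c1c(F)cc(OC)cc1Cl | intermediate
3 | methyl 2-chloro-6-fluoro-4-methoxybenzoate | COC(=O)c1c(F)cc(OC)cc1Cl | intermediate
4 | methyl 2,4,6-trihydroxybenzoate | COC(=O)c1c(O)cc(O)cc1O | starting material
5 | methyl 2-chloro-6-[3,5-dihydroxy-4-(methoxycarbonyl)phenoxy]-4-methoxybenzoate | COC(=O)c1c(Cl)cc(OC)cc1Oc1cc(O)c(C(=O)OC)c(O)c1 | intermediate
6 | methyl 2-chloro-6-[3-hydroxy-4-(methoxycarbonyl)-5-(trifluoromethanesulfonyloxy)phenoxy]-4-methoxybenzoate | COC(=O)c1c(Cl)cc(OC)cc1Oc1cc(O)c(C(=O)OC)c(OS(=O)(=O)C(F)(F)F)c1 | intermediate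
7 | heptanal | CCCCCCC=O | starting material
8 | hydrazine (used as the monohydrate) | NN | starting material
9 | (E)-heptanal hydrazone | CCCCCC/C=N/N | intermediate
10 | methyl 2-heptyl-6-[3-heptyl-5-hydroxy-4-(methoxycarbonyl)phenoxy]-4-methoxybenzoate | CCCCCCCc1cc(Oc2cc(OC)cc(CCCCCCC)c2C(=O)OC)cc(O)c1C(=O)OC | intermediate
11 | 4-(2-carboxy-3-heptyl-5-methoxyphenoxy)-2-heptyl-6-hydroxybenzoic acid | CCCCCCCc1cc(Oc2cc(OC)cc(CCCCCCC)c2C(=O)O)cc(O)c1C(=O)O | target

## Step count and risks

Total step count: 5. Longest linear sequence: 5 (1 → 3 → 5 → 6 → 10 → 11).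

Steps most likely to fail:

Step 4 (twofold nickel/hydrazone coupling). The risks are incomplete second coupling, hydrodehalogenation, and attack of residual hydrazine on the triflate. The fallback sets out from 6 and comes back at 10, and keeps a reversed-polarity C1 donor. Palladium-catalysed α-arylation of 1-nitroheptane, as its nitronate, at both the triflate and the chloride (Pd2(dba)3, XPhos, Cs2CO3, DME, 60–80 °C) gives methyl 2-[3-hydroxy-4-(methoxycarbonyl)-5-(1-nitroheptyl)phenoxy]-4-methoxy-6-(1-nitroheptyl)benzoate F1 as a mixture of diastereomers whose stereocentres are removed next. Radical denitration (Bu3SnH, AIBN, toluene, 100 °C) then replaces both benzylic nitro groups by hydrogen and gives 10.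

Step 2 (SNAr on an ester twisted out of plane by two ortho substituents, with a weakly nucleophilic phenoxide). The fallback sets out from 1 and comes back at 5. Aryllithium 2 is quenched with DMF instead, giving 2-chloro-6-fluoro-4-methoxybenzaldehyde F2, whose coplanar formyl group activates the fluoride much more strongly. SNAr with 4 (K2CO3, DMF, 60 °C) gives methyl 4-(3-chloro-2-formyl-5-methoxyphenoxy)-2,6-dihydroxybenzoate F3. Pinnick oxidation (NaClO2, NaH2PO4, 2-methyl-2-butene, t-BuOH/H2O) gives 2-chloro-6-[3,5-dihydroxy-4-(methoxycarbonyl)phenoxy]-4-methoxybenzoic acid F4, and carboxylate-selective methylation (MeI, KHCO3, DMF, rt) returns 5.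

Step 5 (hydrolysis of two hindered esters). The risks are slow attack at the shielded carbonyls, hydroxide SNAr at the aryloxy carbon ortho to the ester, and decarboxylation of the salicylic half on acidification. The fallback sets out from 10 and comes back at 11. Instead of attacking the carbonyl groups, the O–CH3 bonds are cleaved by SN2 with iodide (LiI, pyridine, reflux; then cold dilute HCl), which leaves the aryl methyl ether untouched at this temperature; no new compound is made on this way (F0).

## Further compounds

F1 | step 4 | methyl 2-[3-hydroxy-4-(methoxycarbonyl)-5-(1-nitroheptyl)phenoxy]-4-methoxy-6-(1-nitroheptyl)benzoate (mixture of diastereomers) | CCCCCCC([N+](=O)[O-])c1cc(Oc2cc(OC)cc(C(CCCCCC)[N+](=O)[O-])c2C(=O)OC)cc(O)c1C(=O)OC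
F2 | step 2 | 2-chloro-6-fluoro-4-methoxybenzaldehyde | O=Cc1c(F)cc(OC)cc1Cl
F3 | step 2 | methyl 4-(3-chloro-2-formyl-5-methoxyphenoxy)-2,6-dihydroxybenzoate | O=Cc1c(Cl)cc(OC)cc1Oc1cc(O)c(C(=O)OC)c(O)c1
F4 | step 2 | 2-chloro-6-[3,5-dihydroxy-4-(methoxycarbonyl)phenoxy]-4-methoxybenzoic acid | OC(=O)c1c(Cl)cc(OC)cc1Oc1cc(O)c(C(=O)OC)c(O)c1
F0 | step 5 | none | none
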